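The numbers in the tables are simulated with made-up constants; noise was put on by code.

No constants came with this flask, so I read one from its own earlier course, the delta run.

- delta: free monomer 0.10 M (fed, over 5.0 min); initiator 4.7 mM; the very flask that is asked about, followed so far; the fed solution adds 1.0 times the starting volume
- flask: free monomer 0.10 M (fed, over 5.0 min); initiator 4.7 mM; time 10 h; the fed solution adds 1.0 times the starting volume

delta run (percent of the free monomer charged)

| time / h | monomer in chains / % | free monomer / % |
|---|---|---|
| 0.417 | 0.5 | 98.0 |
| 0.833 | 4.5 | 95.3 |
| 1.33 | 11.7 | 88.3 |
| 1.50 | 13.4 | 85.6 |
| 2.00 | 21.2 | 78.7 |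
| 2.50 | 26.8 | 71.5 |
| 3.00 | 32.0 | 65.3 |

(scatter of a reading: 0.5 percentage points)

- charges are per starting volume, the dose included; the dosed solution carries all of it
- the average divides the monomer in chains by the number of chains begun, living and dead together
- steps that have been proposed: free monomer + initiator -> living end + monomer in chains; free monomer + living end -> monomer in chains + living end; 2 living end -> dead end A; initiator + monomer in chains -> spent initiator B
- the earlier runs do not show the number of chains; that part of a forecast is a guess

1. average number of monomer units in a chain (chains begun, living or dead) at 10 h
2. part of the free monomer that has reacted at 10 h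

The logarithm of the free monomer fell by 0.154 h⁻¹ between 0.833 h and 1.33 h, but by 0.187 h⁻¹ between 2.00 h and 3.00 h, which was faster. The two halves of that last stretch gave 0.192 h⁻¹ and 0.181 h⁻¹, so within the scatter I read a crossing there: the climb seemed to have stopped, as it does when the loss of living ends catches up with their supply. I called that plateau the burn, the fraction of the free monomer used per hour at the crossing. It is a pseudo-first-order constant that follows the living ends.

I took two extremes from the last reading. If the burn held:

free monomer left = 65.3% × exp(−0.187 h⁻¹ × 7.00 h) = 17.7%

So 82.3% would have reacted. If the burn stopped at once, 34.7% would have reacted. Two proposed steps use up initiator, so I expected the supply to fade, while the living ends present die gradually. I drew the burn falling in a straight line to nothing at 10 h, which halves the exponent: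

free monomer left = 34.0%, reacted 66.0%

The readings do not show the chain count, so I left that a guess.

The forecast gave an average of 45 units in a chain and 75% reacted, the latter above my figure, holding that “living ends should follow √(monomer × initiator)”.

This flask gave 41.6 and 66.9%.

    free monomer + initiator → living end + monomer in chains (k = 0.0567 M⁻¹ min⁻¹)
    free monomer + living end → monomer in chains + living end, rate k2*[living end]*[free monomer] (k = 7.02 M⁻¹ min⁻¹)
    2 living end → dead end A (k = 6.83 M⁻¹ min⁻¹)
    initiator + monomer in chains → spent initiator B (k = 0.641 M⁻¹ min⁻¹)

In this flask, chains grew on the living ends while initiator fell from 40.0% of its charge at 2.50 h to 4.84% at 5.00 h and 0.0141% at 10.0 h. Living ends went from 4.20 × 10⁻⁴ M to 1.32 × 10⁻⁴ M over that span, taking the burn from 0.177 h⁻¹ to 0.0556 h⁻¹. After the last reading this flask spent half of the held burn. Read at 15 h, the halved burn gives 21.3% free monomer left, and the same flask read then held 26.5%.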